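The quinone ring is cut into a C4 and a C2 piece. Its four contiguous carbons O=C–C(OMe)=C(OMe)–C=O are the ring of dimethyl squarate. The remaining C(chromanyl)=CH pair is a terminal alkyne on C3 of the chroman. The key step, a Moore rearrangement, heats the 4-alkynyl-4-hydroxy-2,3-dimethoxycyclobutenone made from both. The four-membered ring opens to a ketene, the six-membered ring closes, and the quinone appears at its final oxidation level beside the untouched C3 stereocentre. The precursor is thus a squaric acid derivative with no six-membered carbocycle at this site. C3 is set earlier by asymmetric hydrogenation of a 2H-chromene-3-carboxylic acid.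

Key step: step 9

Remarks on the chemistry:
- The only stereocentre, C3 of the chroman, is (S) in the target. Its spatial arrangement is unchanged from step 5 onward. The descriptor reads (R) in 7, 8 and 9 only because a carbonyl substituent outranks C2.
- 2,3-Dimethoxybenzene-1,4-diol is assumed to be a catalogue compound.

Step 1
Reactants: 1 2,3-dimethoxybenzene-1,4-diol
Product: 2 2,3-dimethoxy-4-(methoxymethoxy)phenol
Conditions: NaH (1.0 equiv), DMF, 0 °C, Ar; MOMCl (1.0 equiv), 0 °C to rt
Reagents that add atoms: chloromethyl methyl ether (MOMCl), COCCl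
Why: Williamson-type O-alkylation of the monosodium phenoxide; the two hydroxyls of 1 are equivalent by symmetry, so one equivalent each of base and MOMCl should favour the mono-acetal, and recovered 1 and the bis-ether are separable and recyclable.

Step 2
Reactants: 2 2,3-dimethoxy-4-(methoxymethoxy)phenol
Product: 3 2-hydroxy-3,4-dimethoxy-5-(methoxymethoxy)benzaldehyde
Conditions: MgCl2, Et3N, (CH2O)n, MeCN, reflux; aq. citric acid work-up
Reagents that add atoms: paraformaldehyde (as formaldehyde), C=O
Why: Casnati–Skattebøl ortho-formylation: the magnesium phenoxide delivers formaldehyde to the only free ortho position, a second formaldehyde takes up hydride to leave the aldehyde, and the MOM acetal is inert to the basic medium.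

Step 3
Reactants: 3 2-hydroxy-3,4-dimethoxy-5-(methoxymethoxy)benzaldehyde; 4 acrolein
Product: 5 7,8-dimethoxy-6-(methoxymethoxy)-2H-chromene-3-carbaldehyde
Conditions: K2CO3, 1,4-dioxane, reflux
Reagents that add atoms: none
Why: Domino oxa-Michael addition/intramolecular aldol condensation of a salicylaldehyde with acrolein closes the pyran ring and leaves the C3–C4 olefin conjugated to the formyl group.

Step 4
Reactants: 5 7,8-dimethoxy-6-(methoxymethoxy)-2H-chromene-3-carbaldehyde
Product: 6 7,8-dimethoxy-6-(methoxymethoxy)-2H-chromene-3-carboxylic acid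
Conditions: NaClO2, NaH2PO4, 2-methyl-2-butene (excess), t-BuOH/H2O, rt
Reagents that add atoms: sodium chlorite, [Na+].[O-]Cl=O
Why: Pinnick oxidation converts the enal into the acid without touching the olefin, the buffer (about pH 4) spares the MOM acetal, and the alkene scavenger keeps HOCl away from the electron-rich arene.

Step 5
Reactants: 6 7,8-dimethoxy-6-(methoxymethoxy)-2H-chromene-3-carboxylic acid
Product: 7 (3R)-7,8-dimethoxy-6-(methoxymethoxy)chromane-3-carboxylic acid
Conditions: Ru(OAc)2[(S)-H8-BINAP] (cat.), H2 (10 bar), MeOH, 30 °C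
Reagents that add atoms: none
Why: Carboxylate-directed ruthenium-catalysed asymmetric hydrogenation of an α,β-unsaturated acid sets C3: the ring fixes the olefin in the geometry of an (E)-2-alkyl-2-alkenoic acid, for which the (S)-ligand adds H2 to the face that corresponds here to the (3R)-acid (the antipodal ligand is at hand should the sense prove opposite).

Step 6
Reactants: 7 (3R)-7,8-dimethoxy-6-(methoxymethoxy)chromane-3-carboxylic acid
Product: 9 (3R)-7,8-dimethoxy-6-(methoxymethoxy)chromane-3-carbaldehyde, via acyl imidazolide 8 (not isolated)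
Conditions: CDI, CH2Cl2, 0 °C to rt; then DIBAL-H (toluene), −78 °C; aq. tartaric acid quench
Reagents that add atoms: none
Why: Activation as the acyl imidazolide and partial reduction by DIBAL-H at −78 °C give a tetrahedral aluminium adduct that releases the aldehyde only on acidic quench, a known one-pot acid-to-aldehyde reduction that preserves α-stereocentres; 9 is used at once because its α-hydrogen lies β to an aryloxy group.

Step 7
Reactants: 9 (3R)-7,8-dimethoxy-6-(methoxymethoxy)chromane-3-carbaldehyde
Product: 10 (3S)-3-(2,2-dibromoethenyl)-7,8-dimethoxy-6-(methoxymethoxy)chromane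
Conditions: CBr4, PPh3 (2 equiv per CBr4), 2,6-lutidine, CH2Cl2, 0 °C
Reagents that add atoms: carbon tetrabromide, BrC(Br)(Br)Br
Why: First stage of the Corey–Fuchs sequence (Ramirez dibromoolefination), a Wittig-type reaction under essentially neutral conditions that removes the acidic α-formyl hydrogen and so secures the C3 configuration, while lutidine scavenges HBr and protects the MOM acetal.

Step 8
Reactants: 10 (3S)-3-(2,2-dibromoethenyl)-7,8-dimethoxy-6-(methoxymethoxy)chromane; 11 dimethyl squarate
Product: 13 4-{[(3S)-7,8-dimethoxy-6-(methoxymethoxy)chroman-3-yl]ethynyl}-4-hydroxy-2,3-dimethoxycyclobut-2-en-1-one (both epimers at the carbinol carbon), via lithium acetylide 12 (not isolated)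
Conditions: n-BuLi (2.0 equiv), THF, −78 to 0 °C; recool to −78 °C, cannulate into 11 in THF, −78 °C; sat. aq. NH4Cl at −78 °C
Reagents that add atoms: none
Why: Second stage of the Corey–Fuchs sequence (bromine–lithium exchange, Fritsch–Buttenberg–Wiechell shift, deprotonation) gives acetylide 12, whose 1,2-addition to one of the two equivalent carbonyl groups of dimethyl squarate is the standard entry to 4-alkynyl-4-hydroxycyclobutenones; the new carbinol centre forms without control, which is harmless because step 9 erases it.

Step 9
Reactants: 13 4-{[(3S)-7,8-dimethoxy-6-(methoxymethoxy)chroman-3-yl]ethynyl}-4-hydroxy-2,3-dimethoxycyclobut-2-en-1-one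
Product: 16 5-[(3S)-7,8-dimethoxy-6-(methoxymethoxy)chroman-3-yl]-2,3-dimethoxy-1,4-benzoquinone, via alkynylvinylketene 14 (not isolated), via aryl phenoxyl diradical 15 (not isolated)
Conditions: p-xylene (dilute, degassed), reflux (138 °C), Ar
Reagents that add atoms: none
Why: Heating triggers a conrotatory 4π electrocyclic opening of the cyclobutenone C1–C4 bond in which the donor hydroxyl rotates outward (torquoselectivity), so that the alkynyl group of ketene 14 points at the ketene carbon. The ketene carbon then bonds to the distal alkyne carbon (the one bearing the chroman) in a 6-endo-dig closure that gives the aromatic σ-aryl/phenoxyl diradical 15, and transfer of the hydroxyl hydrogen to the σ-radical carbon yields the quinone at its final oxidation level. This is the Moore rearrangement of 4-alkynyl-4-hydroxycyclobutenones, a known reaction type that applies directly. No stereocentre is formed: the carbinol centre of 13 (either epimer) is erased, and C3 of the chroman is a spectator under neutral, aprotic conditions. The step needs 6-endo over 5-exo closure (the latter would lead to an alkylidenecyclopentenedione), and the sp3 alkyl substituent on the alkyne secures this because it cannot stabilise the exocyclic vinyl radical of the 5-exo mode. Regiochemistry is not an issue, because the two carbonyl groups of 11 are equivalent and the alkyne carbons are placed unambiguously, C(chromanyl) next to the former ketene carbon and CH next to the former carbinol carbon.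

Step 10
Reactants: 16 5-[(3S)-7,8-dimethoxy-6-(methoxymethoxy)chroman-3-yl]-2,3-dimethoxy-1,4-benzoquinone
Product: 17 5-[(3S)-6-hydroxy-7,8-dimethoxychroman-3-yl]-2,3-dimethoxy-1,4-benzoquinone (target)
Conditions: HCl (1.25 M in MeOH), 0 °C to rt
Reagents that add atoms: none
Why: Acid-catalysed transacetalisation cleaves the phenolic MOM acetal to dimethoxymethane, and methanol is the solvent of choice because any exchange at the vinylogous ester methoxy groups of the quinone is degenerate.

Compound list
1 | 2,3-dimethoxybenzene-1,4-diol | COc1c(O)ccc(O)c1OC | starting material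
2 | 2,3-dimethoxy-4-(methoxymethoxy)phenol | COCOc1ccc(O)c(OC)c1OC | intermediate
3 | 2-hydroxy-3,4-dimethoxy-5-(methoxymethoxy)benzaldehyde | COCOc1cc(C=O)c(O)c(OC)c1OC | intermediate
4 | acrolein (prop-2-enal) | C=CC=O | starting material
5 | 7,8-dimethoxy-6-(methoxymethoxy)-2H-chromene-3-carbaldehyde | O=CC1=Cc2cc(OCOC)c(OC)c(OC)c2OC1 | intermediate
6 | 7,8-dimethoxy-6-(methoxymethoxy)-2H-chromene-3-carboxylic acid | OC(=O)C1=Cc2cc(OCOC)c(OC)c(OC)c2OC1 | intermediate
7 | (3R)-7,8-dimethoxy-6-(methoxymethoxy)chromane-3-carboxylic acid | OC(=O)[C@H]1COc2c(cc(OCOC)c(OC)c2OC)C1 | intermediate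
8 | 1-{[(3R)-7,8-dimethoxy-6-(methoxymethoxy)chroman-3-yl]carbonyl}imidazole | O=C([C@H]1COc2c(cc(OCOC)c(OC)c2OC)C1)n1ccnc1 | intermediate
9 | (3R)-7,8-dimethoxy-6-(methoxymethoxy)chromane-3-carbaldehyde | O=C[C@H]1COc2c(cc(OCOC)c(OC)c2OC)C1 | intermediate
10 | (3S)-3-(2,2-dibromoethenyl)-7,8-dimethoxy-6-(methoxymethoxy)chromane | BrC(Br)=C[C@H]1COc2c(cc(OCOC)c(OC)c2OC)C1 | intermediate
11 | dimethyl squarate (3,4-dimethoxycyclobut-3-ene-1,2-dione) | COC1=C(OC)C(=O)C1=O | starting material
12 | lithium acetylide of (3S)-3-ethynyl-7,8-dimethoxy-6-(methoxymethoxy)chromane | [Li]C#C[C@H]1COc2c(cc(OCOC)c(OC)c2OC)C1 | intermediate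
13 | 4-{[(3S)-7,8-dimethoxy-6-(methoxymethoxy)chroman-3-yl]ethynyl}-4-hydroxy-2,3-dimethoxycyclobut-2-en-1-one (carbinol carbon: both epimers) | COC1=C(OC)C(O)(C#C[C@H]2COc3c(cc(OCOC)c(OC)c3OC)C2)C1=O | intermediate
14 | (3Z)-6-[(3S)-7,8-dimethoxy-6-(methoxymethoxy)chroman-3-yl]-4-hydroxy-2,3-dimethoxyhexa-1,3-dien-5-yn-1-one (alkynylvinylketene) | O=C=C(OC)/C(OC)=C(/O)C#C[C@H]1COc2c(cc(OCOC)c(OC)c2OC)C1 | intermediate
15 | 4-hydroxy-2,3-dimethoxy-6-[(3S)-chroman-3-yl]phenoxyl-5-yl diradical (chroman substituted as in 13) | COc1c(OC)c(O)[c]c([C@H]2COc3c(cc(OCOC)c(OC)c3OC)C2)c1[O] | intermediate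
16 | 5-[(3S)-7,8-dimethoxy-6-(methoxymethoxy)chroman-3-yl]-2,3-dimethoxy-1,4-benzoquinone | COC1=C(OC)C(=O)C([C@H]2COc3c(cc(OCOC)c(OC)c3OC)C2)=CC1=O | intermediate
17 | 5-[(3S)-6-hydroxy-7,8-dimethoxychroman-3-yl]-2,3-dimethoxy-1,4-benzoquinone | COC1=C(OC)C(=O)C([C@H]2COc3c(cc(O)c(OC)c3OC)C2)=CC1=O | target

Total step count: 10. Longest linear sequence: 10 steps (1 to 17).

Steps most likely to fail

Step 9. The σ-radical centre of the diradical may be intercepted by hydrogen transfer from the activated C2–H or C4–H bonds of the chroman, or closure may leak into the 5-exo mode. Both would erode quinone formation. The fallback sets out from 13 and replaces the open-shell closure by a closed-shell one. Semihydrogenation of the alkyne (H2, Pd/CaCO3 poisoned with Pb(OAc)2, quinoline, EtOAc) should give the (Z)-alkenylcyclobutenone F1. Heating it in toluene brings about ring opening, 6π electrocyclisation of the dienylketene and tautomerisation to the hydroquinone F2. Oxidation with Ag2O in CH2Cl2 comes back to the route at 16.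

Step 5. Facial discrimination may be insufficient, or hydrogen uptake sluggish, on the electron-rich, ring-constrained trisubstituted olefin. The fallback sets out from 6 and replaces catalysis by separation of covalent diastereomers.
- Hydrogenation over Pd/C (H2, EtOAc) gives the racemic chromane-3-carboxylic acid F3.
- N-acylation of (S)-4-benzyloxazolidin-2-one with it (DCC, DMAP, CH2Cl2) gives the (3R)-imide F4 and the (3S)-imide F5. These are separated by chromatography and assigned by correlation.
- Cleavage of F4 with LiOH/H2O2 (THF/H2O, 0 °C) comes back to the route at 7.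

Step 6. The acyl imidazolide may be over-reduced, and configuration may erode by enolisation or reversible β-elimination of the aryloxide while imidazole is present. The fallback sets out from 7 and splits the redox adjustment into two selective operations. Full reduction with BH3·THF (0 °C to rt) gives the (3S)-chroman-3-ylmethanol F6. Oxidation with Dess–Martin periodinane buffered by NaHCO3 (CH2Cl2, 0 °C) comes back to the route at 9, which is carried into step 7 without storage.

Further compounds
F1 | step 9 | 4-{(Z)-2-[(3S)-7,8-dimethoxy-6-(methoxymethoxy)chroman-3-yl]ethenyl}-4-hydroxy-2,3-dimethoxycyclobut-2-en-1-one | COC1=C(OC)C(O)(/C=C\[C@H]2COc3c(cc(OCOC)c(OC)c3OC)C2)C1=O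
F2 | step 9 | 5-[(3S)-7,8-dimethoxy-6-(methoxymethoxy)chroman-3-yl]-2,3-dimethoxybenzene-1,4-diol | COc1c(O)cc([C@H]2COc3c(cc(OCOC)c(OC)c3OC)C2)c(O)c1OC
F3 | step 5 | racemic 7,8-dimethoxy-6-(methoxymethoxy)chromane-3-carboxylic acid | OC(=O)C1COc2c(cc(OCOC)c(OC)c2OC)C1
F4 | step 5 | (4S)-4-benzyl-3-{[(3R)-7,8-dimethoxy-6-(methoxymethoxy)chroman-3-yl]carbonyl}oxazolidin-2-one | O=C([C@H]1COc2c(cc(OCOC)c(OC)c2OC)C1)N1[C@@H](Cc2ccccc2)COC1=O
F5 | step 5 | (4S)-4-benzyl-3-{[(3S)-7,8-dimethoxy-6-(methoxymethoxy)chroman-3-yl]carbonyl}oxazolidin-2-one | O=C([C@@H]1COc2c(cc(OCOC)c(OC)c2OC)C1)N1[C@@H](Cc2ccccc2)COC1=O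
F6 | step 6 | [(3S)-7,8-dimethoxy-6-(methoxymethoxy)chroman-3-yl]methanol | OC[C@H]1COc2c(cc(OCOC)c(OC)c2OC)C1
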